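**Retrosynthetic overview**

- Feature: the only ring is the oxocene O–C7–C8–C9=C10–C11–C12(Br)–C13(Et). Its Z-alkene C9=C10 lies γ,δ to C13, so with C13 as a lactone carbonyl the ring is the product of a Claisen rearrangement.
- Late disconnections: C6–OAc; C3=C4 by E-selective Horner–Wadsworth–Emmons enyne formation; C5–C6 by chelation-controlled Mukaiyama acetate aldol on the C6 aldehyde; C12–Br by invertive bromination of the C12 alcohol.
- Middle disconnections: C14–C15 (cuprate on the C14 triflate); C13–H and C14–O (lactone methylenation, hydrosilation tethered from the C12 oxygen, Tamao–Fleming oxidation); C12–O (enolate hydroxylation).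
- Key disconnection: C11–C12 of the eight-membered lactone, traced back to the ketene acetal of a syn-1,3-diol. C7 comes from dimethyl (R)-malate, C9–C11 from a vinyl Grignard reagent, C12–C13 from a selenoacetal.
- Ring order: a sacrificial 1,3-dioxane (step 7), then the oxocene by two-atom ring expansion (step 9).

Key step: step 9

Remark: target numbering C1 (alkyne CH) to C15 (ethyl CH3) is used for all intermediates. Selenoxide 13 is a mixture of epimers at selenium, which is without consequence because selenium is lost in step 9.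

**Route**

Step 1
Reactants: 1 dimethyl (R)-malate
Product: 2 methyl (3R)-3,4-dihydroxybutanoate
Conditions: BH3·SMe2 (1.05 equiv), NaBH4 (5 mol %), THF, 0 °C → rt; MeOH quench
Reagents that add atoms: none
Why: hydroxyl-directed chemoselective borane reduction, in which the alkoxyborane formed at the free hydroxyl delivers hydride only to the adjacent ester, so the remote ester and the future C7 stereocentre are untouched.

Step 2
Reactants: 2 methyl (3R)-3,4-dihydroxybutanoate
Product: 3 methyl (3R)-4-[(tert-butyldiphenylsilyl)oxy]-3-hydroxybutanoate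
Conditions: TBDPSCl, imidazole, DMF, 0 °C (crude 2 used at once to avoid lactonisation)
Reagents that add atoms: tert-butyl(chloro)diphenylsilane, CC(C)(C)[Si](Cl)(c1ccccc1)c1ccccc1
Why: selective silylation of the primary hydroxyl, since the bulky silyl chloride reacts much faster there than at the secondary hydroxyl.

Step 3
Reactants: 3 methyl (3R)-4-[(tert-butyldiphenylsilyl)oxy]-3-hydroxybutanoate
Product: 4 (3R)-4-[(tert-butyldiphenylsilyl)oxy]-3-hydroxy-N-methoxy-N-methylbutanamide
Conditions: MeNH(OMe)·HCl, i-PrMgCl, THF, −20 → 0 °C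
Reagents that add atoms: N,O-dimethylhydroxylamine hydrochloride, CNOC.Cl
Why: ester aminolysis by the chloromagnesium amide (Weinreb amide formation), which tolerates the β-hydroxyl as its magnesium alkoxide.

Step 4
Reactants: 4 (3R)-4-[(tert-butyldiphenylsilyl)oxy]-3-hydroxy-N-methoxy-N-methylbutanamide; 5 vinylmagnesium bromide
Product: 6 (5R)-6-[(tert-butyldiphenylsilyl)oxy]-5-hydroxyhex-1-en-3-one
Conditions: CH2=CHMgBr (3 equiv), THF, −78 → 0 °C; inverse quench into cold 1 M HCl
Reagents that add atoms: vinylmagnesium bromide 5, C=C[Mg]Br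
Why: Weinreb ketone synthesis, in which the stable magnesium chelate prevents over-addition and the acidic inverse quench keeps the released amine from adding to the enone.

Step 5
Reactants: 6 (5R)-6-[(tert-butyldiphenylsilyl)oxy]-5-hydroxyhex-1-en-3-one
Product: 7 (3S,5R)-6-[(tert-butyldiphenylsilyl)oxy]hex-1-ene-3,5-diol (syn-1,3-diol)
Conditions: Et2BOMe, THF/MeOH (4:1), −78 °C; NaBH4, −78 °C; AcOH quench, MeOH co-evaporation
Reagents that add atoms: none
Why: Narasaka–Prasad reduction, in which external hydride attacks the six-membered boron chelate of the β-hydroxy ketone axially and sets the C9 carbinol (3S) syn to the C7 hydroxyl by 1,3-induction.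

Step 6
Reactants: 8 diphenyl diselenide; 9 bromoacetaldehyde diethyl acetal
Product: 11 2-(phenylselanyl)acetaldehyde diethyl acetal, via sodium benzeneselenolate 10 (not isolated)
Conditions: NaBH4, EtOH, 0 °C → rt; then 9, reflux
Reagents that add atoms: diphenyl diselenide 8, c1ccc(cc1)[Se][Se]c1ccccc1; bromoacetaldehyde diethyl acetal 9, CCOC(CBr)OCC
Why: reductive cleavage of the Se–Se bond followed by SN2 displacement of the primary bromide by the soft selenolate.

Step 7
Reactants: 7 (3S,5R)-6-[(tert-butyldiphenylsilyl)oxy]hex-1-ene-3,5-diol; 11 2-(phenylselanyl)acetaldehyde diethyl acetal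
Product: 12 (2R,4S,6R)-4-ethenyl-2-[(phenylselanyl)methyl]-6-{[(tert-butyldiphenylsilyl)oxy]methyl}-1,3-dioxane (all-cis)
Conditions: PPTS (cat.), toluene, reflux, removal of EtOH
Reagents that add atoms: 2-(phenylselanyl)acetaldehyde diethyl acetal 11, CCOC(C[Se]c1ccccc1)OCC
Why: acid-catalysed transacetalisation under thermodynamic control, in which the syn-diol gives the single all-equatorial 2,4,6-cis dioxane, so the new acetal centre is set by equilibration.

Step 8
Reactants: 12 all-cis selenoacetal dioxane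
Product: 13 (2R,4S,6R)-4-ethenyl-2-[(phenylseleninyl)methyl]-6-{[(tert-butyldiphenylsilyl)oxy]methyl}-1,3-dioxane (selenoxide)
Conditions: NaIO4, NaHCO3, MeOH/H2O, rt
Reagents that add atoms: sodium periodate, [Na+].[O-]I(=O)(=O)=O
Why: chemoselective oxidation of the selenide to the selenoxide, which survives at room temperature because its only β-hydrogen is the acetal C–H, towards which syn-elimination is slow.

Step 9
Reactants: 13 selenoxide dioxane
Product: 15 (5Z,8R)-8-{[(tert-butyldiphenylsilyl)oxy]methyl}-3,4,7,8-tetrahydro-2H-oxocin-2-one (lactone), via ketene acetal 14 (not isolated)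
Conditions: DBU (3 equiv), degassed xylene, 140 °C
Reagents that add atoms: none
Why: Heating with DBU triggers syn-elimination of PhSeOH (held by the base) to give the 2-methylidene-1,3-dioxane 14, whose CH2=C(O)–O–C9–C10=C11 array undergoes a concerted suprafacial [3,3]-sigmatropic shift that forms C11–C12, breaks the allylic C9–O bond and turns the acetal carbon into the C13 lactone carbonyl. The closest known reaction type is the Claisen rearrangement of cyclic ketene acetals (2-methylidene-4-vinyl-1,3-dioxanes and their ring homologues, commonly unmasked by selenoxide elimination) to medium-ring unsaturated lactones. The eight-membered ring is closed by ring expansion and not by end-to-end cyclisation: the dioxane grows by the two vinyl carbons through a bicyclo[3.3.1]-like transition state in which the dioxane twists so that the vinyl group is pseudo-axial over the ketene acetal while the silyloxymethyl group stays pseudo-equatorial. No stereocentre is created, since C9 is destroyed and C7 (R, from malate) takes no part and is carried over unchanged. The selectivity needed is alkene geometry, and the substrate enforces it because the new C9=C10 bond forms inside the eight-membered ring of the bicyclic transition state and can only be Z. The irreversible formation of the C=O bond drives the reaction, and the basic aprotic medium protects the acid-labile ketene acetal until it rearranges.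

Step 10
Reactants: 15 lactone
Product: 17 (3R,5Z,8R)-8-{[(tert-butyldiphenylsilyl)oxy]methyl}-3-hydroxy-3,4,7,8-tetrahydro-2H-oxocin-2-one (12R; OH cis to the C7 substituent), via potassium enolate 16 (not isolated)
Conditions: KN(SiMe3)2, THF, −78 °C; then trans-3-phenyl-2-(phenylsulfonyl)oxaziridine, −78 °C; aq. NH4Cl
Reagents that add atoms: trans-3-phenyl-2-(phenylsulfonyl)oxaziridine, O=S(=O)(c1ccccc1)N1OC1c1ccccc1
Why: Davis oxidation of the endocyclic potassium enolate, in which the oxaziridine should attack the exposed outer face of the tub-shaped ring (the inner face is screened by the C9=C10 alkene) and, with the C7 substituent pseudo-equatorial, place the hydroxyl cis to it (12R).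

Step 11
Reactants: 17 (12R)-hydroxy lactone
Product: 18 (3R,5Z,8R)-8-{[(tert-butyldiphenylsilyl)oxy]methyl}-3-[(trimethylsilyl)oxy]-3,4,7,8-tetrahydro-2H-oxocin-2-one
Conditions: Me3SiCl, Et3N, CH2Cl2, 0 °C
Reagents that add atoms: chlorotrimethylsilane, C[Si](C)(C)Cl
Why: routine silylation that masks the acidic hydroxyl before the titanium reagent.

Step 12
Reactants: 18 silyloxy lactone
Product: 19 (3R,5Z,8R)-8-{[(tert-butyldiphenylsilyl)oxy]methyl}-2-methylidene-3-[(trimethylsilyl)oxy]-3,4,7,8-tetrahydro-2H-oxocine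
Conditions: Cp2TiMe2 (2.5 equiv), toluene, 70 °C, dark; base-washed glassware
Reagents that add atoms: dimethyltitanocene, [CH3-].[CH3-].[Ti+4].c1cc[cH-]c1.c1cc[cH-]c1
Why: Petasis methylenation, in which the titanium methylidene adds to the lactone carbonyl by [2+2] cycloaddition and cycloreversion under neutral conditions that spare the silyl ethers and the ring alkene.

Step 13
Reactants: 19 silyloxy enol ether
Product: 20 (3R,5Z,8R)-8-{[(tert-butyldiphenylsilyl)oxy]methyl}-2-methylidene-3,4,7,8-tetrahydro-2H-oxocin-3-ol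
Conditions: K2CO3 (cat.), MeOH, 0 °C
Reagents that add atoms: none
Why: base-catalysed methanolysis removes only the labile trimethylsilyl ether and leaves the acid-sensitive enol ether and the TBDPS ether intact.

Step 14
Reactants: 20 hydroxy enol ether
Product: 22 cis-fused bicyclic siloxane in which O–SiMe2–CH2 links the C12 oxygen to C13 (C7 CH2OTBDPS, C12 O and C13 CH2 all cis on the oxocene), via dimethylsilyl ether 21 (not isolated)
Conditions: (HMe2Si)2NH (neat), rt → 40 °C, evaporate; Pt2[(CH2=CHSiMe2)2O]3 (zerovalent platinum, 0.5 mol %), toluene, 60 °C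
Reagents that add atoms: 1,1,3,3-tetramethyldisilazane, C[SiH](C)N[SiH](C)C
Why: platinum-catalysed intramolecular (5-endo) hydrosilation of an α-silyloxy enol ether, in which silicon goes to C14 and hydrogen to C13 from the face opposite C11, so the oxasilolane closes cis-fused and C14 ends cis to the C12 oxygen and to the C7 substituent (the 2,3-syn rule of this reaction).

Step 15
Reactants: 22 bicyclic siloxane
Product: 23 (2R,3R,5Z,8R)-8-{[(tert-butyldiphenylsilyl)oxy]methyl}-2-(hydroxymethyl)-3,4,7,8-tetrahydro-2H-oxocin-3-ol (7R,12R,13R diol)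
Conditions: 30 % H2O2, KF, KHCO3, THF/MeOH, rt
Reagents that add atoms: hydrogen peroxide, OO
Why: Tamao–Fleming oxidation of the alkoxysilane C–Si bond to C–OH, which is inert towards the isolated Z-alkene and the TBDPS ether.

Step 16
Reactants: 23 diol
Product: 25 [(2R,3R,5Z,8R)-8-{[(tert-butyldiphenylsilyl)oxy]methyl}-3-[(triethylsilyl)oxy]-3,4,7,8-tetrahydro-2H-oxocin-2-yl]methyl trifluoromethanesulfonate, via hydroxy triflate 24 (not isolated)
Conditions: Tf2O (1.05 equiv), 2,6-lutidine, CH2Cl2, −78 °C; then Et3SiOTf, −78 → 0 °C; used crude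
Reagents that add atoms: trifluoromethanesulfonic anhydride, O=S(=O)(OS(=O)(=O)C(F)(F)F)C(F)(F)F; triethylsilyl trifluoromethanesulfonate, CC[Si](CC)(CC)OS(=O)(=O)C(F)(F)F
Why: kinetic sulfonylation of the primary hydroxyl at low temperature followed by silylation of the remaining secondary hydroxyl in the same flask, which blocks oxetane formation in the next step.

Step 17
Reactants: 25 triflate silyl ether
Product: 26 (2R,3R,5Z,8R)-8-{[(tert-butyldiphenylsilyl)oxy]methyl}-2-ethyl-3-[(triethylsilyl)oxy]-3,4,7,8-tetrahydro-2H-oxocine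
Conditions: Me2CuLi (from MeLi and CuI), Et2O, −40 → 0 °C
Reagents that add atoms: lithium dimethylcuprate, [Li+].C[Cu-]C (made in the flask from methyllithium, [Li]C, and CuI)
Why: SN2 displacement of a primary triflate by a Gilman cuprate, which completes the C13 ethyl group (C14–C15) without touching a stereocentre.

Step 18
Reactants: 26 ethyl silyl ether
Product: 27 (2R,3R,5Z,8R)-8-{[(tert-butyldiphenylsilyl)oxy]methyl}-2-ethyl-3,4,7,8-tetrahydro-2H-oxocin-3-ol (12R alcohol)
Conditions: PPTS, MeOH/CH2Cl2, rt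
Reagents that add atoms: none
Why: mild acid-catalysed methanolysis cleaves the triethylsilyl ether far faster than the primary TBDPS ether.

Step 19
Reactants: 27 (12R)-alcohol
Product: 28 tert-butyl{[(2R,4Z,7S,8R)-7-bromo-8-ethyl-3,6,7,8-tetrahydro-2H-oxocin-2-yl]methoxy}diphenylsilane (12S bromide)
Conditions: CBr4, P(n-C8H17)3, toluene, 70 °C
Reagents that add atoms: carbon tetrabromide, BrC(Br)(Br)Br
Why: Appel-type bromination, in which bromide displaces the alkoxyphosphonium ion by SN2 and inverts C12 from R to S, placing bromine trans to the C13 ethyl group.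

Step 20
Reactants: 28 bromide
Product: 29 [(2R,4Z,7S,8R)-7-bromo-8-ethyl-3,6,7,8-tetrahydro-2H-oxocin-2-yl]methanol
Conditions: HF·pyridine, pyridine, THF, 0 °C → rt
Reagents that add atoms: none
Why: fluoride cleavage of the Si–O bond under buffered, non-basic conditions that cannot eliminate the secondary bromide.

Step 21
Reactants: 29 primary alcohol
Product: 30 (2R,4Z,7S,8R)-7-bromo-8-ethyl-3,6,7,8-tetrahydro-2H-oxocine-2-carbaldehyde (C6 aldehyde; used at once)
Conditions: Dess–Martin periodinane, NaHCO3, CH2Cl2, 0 °C → rt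
Reagents that add atoms: none
Why: Dess–Martin oxidation under buffered, base-free conditions that do not epimerise the α-alkoxy aldehyde at C7.

Step 22
Reactants: 30 C6 aldehyde; 31 1-(tert-butyldimethylsilyloxy)-1-methoxyethene
Product: 32 methyl (3R)-3-[(2R,4Z,7S,8R)-7-bromo-8-ethyl-3,6,7,8-tetrahydro-2H-oxocin-2-yl]-3-hydroxypropanoate
Conditions: MgBr2·OEt2 (3 equiv), CH2Cl2, −78 → −30 °C; aq. NH4Cl
Reagents that add atoms: 1-(tert-butyldimethylsilyloxy)-1-methoxyethene 31, C=C(OC)O[Si](C)(C)C(C)(C)C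
Why: chelation-controlled Mukaiyama aldol, in which MgBr2 bridges the aldehyde oxygen and the ring oxygen on C7 and the silyl ketene acetal attacks the five-membered chelate from the side of the C7 hydrogen, giving the 6,7-syn (6R) aldol.

Step 23
Reactants: 32 β-hydroxy ester
Product: 33 methyl (3R)-3-[(2R,4Z,7S,8R)-7-bromo-8-ethyl-3,6,7,8-tetrahydro-2H-oxocin-2-yl]-3-[(triethylsilyl)oxy]propanoate
Conditions: Et3SiCl, imidazole, DMF, 0 °C
Reagents that add atoms: chlorotriethylsilane, CC[Si](Cl)(CC)CC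
Why: routine silylation that prevents retro-aldol and β-elimination in the next two steps.

Step 24
Reactants: 33 β-silyloxy ester
Product: 34 (3R)-3-[(2R,4Z,7S,8R)-7-bromo-8-ethyl-3,6,7,8-tetrahydro-2H-oxocin-2-yl]-3-[(triethylsilyl)oxy]propanal (C4 aldehyde)
Conditions: i-Bu2AlH (1.1 equiv), CH2Cl2, −78 °C; MeOH, then aq. KNaC4H4O6
Reagents that add atoms: none
Why: partial reduction of the ester, in which the tetrahedral aluminium hemiacetal is stable at −78 °C and releases the aldehyde only on work-up.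

Step 25
Reactants: 35 3-bromo-1-(trimethylsilyl)prop-1-yne; 36 triethyl phosphite
Product: 37 diethyl [3-(trimethylsilyl)prop-2-yn-1-yl]phosphonate
Conditions: neat, 120 °C, EtBr distilled off
Reagents that add atoms: 3-bromo-1-(trimethylsilyl)prop-1-yne 35, C[Si](C)(C)C#CCBr; triethyl phosphite 36, CCOP(OCC)OCC
Why: Michaelis–Arbuzov reaction of a reactive propargylic bromide.

Step 26
Reactants: 34 C4 aldehyde; 37 diethyl [3-(trimethylsilyl)prop-2-yn-1-yl]phosphonate
Product: 39 (3E,6R)-6-[(2R,4Z,7S,8R)-7-bromo-8-ethyl-3,6,7,8-tetrahydro-2H-oxocin-2-yl]-6-[(triethylsilyl)oxy]-1-(trimethylsilyl)hex-3-en-1-yne, via lithiated phosphonate 38 (not isolated)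
Conditions: LiN(SiMe3)2, THF, −78 °C; then 34, −78 → 0 °C
Reagents that add atoms: diethyl [3-(trimethylsilyl)prop-2-yn-1-yl]phosphonate 37, CCOP(=O)(CC#C[Si](C)(C)C)OCC
Why: Horner–Wadsworth–Emmons olefination with a propargyl-stabilised phosphonate anion, which should give the conjugated enyne E-selectively by equilibration to the anti oxaphosphetane, while the low temperature spares the secondary bromide.

Step 27
Reactants: 39 bis-silylated enyne
Product: 40 (1R,3E)-1-[(2R,4Z,7S,8R)-7-bromo-8-ethyl-3,6,7,8-tetrahydro-2H-oxocin-2-yl]hex-3-en-5-yn-1-ol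
Conditions: Bu4NF, AcOH (1:1), THF, 0 °C → rt
Reagents that add atoms: none
Why: fluoride cleaves both the O–SiEt3 and the alkynyl C–SiMe3 bonds, and the acetic acid buffer suppresses E2 loss of HBr towards the allylic C11 hydrogens.

Step 28
Reactants: 40 hydroxy enyne
Product: 41 (1R,3E)-1-[(2R,4Z,7S,8R)-7-bromo-8-ethyl-3,6,7,8-tetrahydro-2H-oxocin-2-yl]hex-3-en-5-yn-1-yl acetate (target; 6R,7R,12S,13R)
Conditions: Ac2O, pyridine, DMAP (cat.), CH2Cl2, 0 °C → rt
Reagents that add atoms: acetic anhydride, CC(=O)OC(C)=O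
Why: DMAP-catalysed acylation of the secondary C6 alcohol with retention, under conditions that leave the terminal alkyne and the bromide alone.

**Compound list**

1 | dimethyl (R)-malate | O[C@H](CC(=O)OC)C(=O)OC | starting material
2 | methyl (3R)-3,4-dihydroxybutanoate | O[C@H](CC(=O)OC)CO | intermediate
3 | methyl (3R)-4-[(tert-butyldiphenylsilyl)oxy]-3-hydroxybutanoate | O[C@H](CC(=O)OC)CO[Si](c1ccccc1)(c1ccccc1)C(C)(C)C | intermediate
4 | (3R)-4-[(tert-butyldiphenylsilyl)oxy]-3-hydroxy-N-methoxy-N-methylbutanamide | O[C@H](CC(=O)N(C)OC)CO[Si](c1ccccc1)(c1ccccc1)C(C)(C)C | intermediate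
5 | vinylmagnesium bromide | C=C[Mg]Br | starting material
6 | (5R)-6-[(tert-butyldiphenylsilyl)oxy]-5-hydroxyhex-1-en-3-one | O[C@H](CC(=O)C=C)CO[Si](c1ccccc1)(c1ccccc1)C(C)(C)C | intermediate
7 | (3S,5R)-6-[(tert-butyldiphenylsilyl)oxy]hex-1-ene-3,5-diol | O[C@H](C=C)C[C@H](CO[Si](c1ccccc1)(c1ccccc1)C(C)(C)C)O | intermediate
8 | diphenyl diselenide | c1ccc(cc1)[Se][Se]c1ccccc1 | starting material
9 | bromoacetaldehyde diethyl acetal | CCOC(CBr)OCC | starting material
10 | sodium benzeneselenolate | [Na+].[Se-]c1ccccc1 | intermediate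
11 | 2-(phenylselanyl)acetaldehyde diethyl acetal | CCOC(C[Se]c1ccccc1)OCC | intermediate
12 | (2R,4S,6R)-4-ethenyl-2-[(phenylselanyl)methyl]-6-{[(tert-butyldiphenylsilyl)oxy]methyl}-1,3-dioxane | c1ccccc1[Se]C[C@@H]1O[C@H](C=C)C[C@H](CO[Si](c2ccccc2)(c2ccccc2)C(C)(C)C)O1 | intermediate
13 | (2R,4S,6R)-4-ethenyl-2-[(phenylseleninyl)methyl]-6-{[(tert-butyldiphenylsilyl)oxy]methyl}-1,3-dioxane (mixture at Se) | O=[Se](C[C@@H]1O[C@H](C=C)C[C@H](CO[Si](c2ccccc2)(c2ccccc2)C(C)(C)C)O1)c1ccccc1 | intermediate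
14 | (4S,6R)-4-ethenyl-2-methylidene-6-{[(tert-butyldiphenylsilyl)oxy]methyl}-1,3-dioxane (cis ketene acetal) | C=C1O[C@H](C=C)C[C@H](CO[Si](c2ccccc2)(c2ccccc2)C(C)(C)C)O1 | intermediate
15 | (5Z,8R)-8-{[(tert-butyldiphenylsilyl)oxy]methyl}-3,4,7,8-tetrahydro-2H-oxocin-2-one | CC(C)(C)[Si](c1ccccc1)(c1ccccc1)OC[C@H]1C/C=C\CCC(=O)O1 | intermediate
16 | potassium enolate of lactone 15 | CC(C)(C)[Si](c1ccccc1)(c1ccccc1)OC[C@H]1C/C=C\C/C=C(/[O-])O1.[K+] | intermediate
17 | (3R,5Z,8R)-8-{[(tert-butyldiphenylsilyl)oxy]methyl}-3-hydroxy-3,4,7,8-tetrahydro-2H-oxocin-2-one | CC(C)(C)[Si](c1ccccc1)(c1ccccc1)OC[C@H]1C/C=C\C[C@@H](O)C(=O)O1 | intermediate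
18 | (3R,5Z,8R)-8-{[(tert-butyldiphenylsilyl)oxy]methyl}-3-[(trimethylsilyl)oxy]-3,4,7,8-tetrahydro-2H-oxocin-2-one | CC(C)(C)[Si](c1ccccc1)(c1ccccc1)OC[C@H]1C/C=C\C[C@@H](O[Si](C)(C)C)C(=O)O1 | intermediate
19 | (3R,5Z,8R)-8-{[(tert-butyldiphenylsilyl)oxy]methyl}-2-methylidene-3-[(trimethylsilyl)oxy]-3,4,7,8-tetrahydro-2H-oxocine | CC(C)(C)[Si](c1ccccc1)(c1ccccc1)OC[C@H]1C/C=C\C[C@@H](O[Si](C)(C)C)C(=C)O1 | intermediate
20 | (3R,5Z,8R)-8-{[(tert-butyldiphenylsilyl)oxy]methyl}-2-methylidene-3,4,7,8-tetrahydro-2H-oxocin-3-ol | CC(C)(C)[Si](c1ccccc1)(c1ccccc1)OC[C@H]1C/C=C\C[C@@H](O)C(=C)O1 | intermediate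
21 | dimethylsilyl ether of 20 (C12–O–SiHMe2) | CC(C)(C)[Si](c1ccccc1)(c1ccccc1)OC[C@H]1C/C=C\C[C@@H](O[SiH](C)C)C(=C)O1 | intermediate
22 | cis-fused bicyclic siloxane (C12–O–SiMe2–C14H2–C13; C7, C12 and C13 substituents all cis) | CC(C)(C)[Si](c1ccccc1)(c1ccccc1)OC[C@H]1C/C=C\C[C@H]2O[Si](C)(C)C[C@H]2O1 | intermediate
23 | (2R,3R,5Z,8R)-8-{[(tert-butyldiphenylsilyl)oxy]methyl}-2-(hydroxymethyl)-3,4,7,8-tetrahydro-2H-oxocin-3-ol | CC(C)(C)[Si](c1ccccc1)(c1ccccc1)OC[C@H]1C/C=C\C[C@@H](O)[C@@H](CO)O1 | intermediate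
24 | [(2R,3R,5Z,8R)-8-{[(tert-butyldiphenylsilyl)oxy]methyl}-3-hydroxy-3,4,7,8-tetrahydro-2H-oxocin-2-yl]methyl trifluoromethanesulfonate | CC(C)(C)[Si](c1ccccc1)(c1ccccc1)OC[C@H]1C/C=C\C[C@@H](O)[C@@H](COS(=O)(=O)C(F)(F)F)O1 | intermediate
25 | [(2R,3R,5Z,8R)-8-{[(tert-butyldiphenylsilyl)oxy]methyl}-3-[(triethylsilyl)oxy]-3,4,7,8-tetrahydro-2H-oxocin-2-yl]methyl trifluoromethanesulfonate | CC(C)(C)[Si](c1ccccc1)(c1ccccc1)OC[C@H]1C/C=C\C[C@@H](O[Si](CC)(CC)CC)[C@@H](COS(=O)(=O)C(F)(F)F)O1 | intermediate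
26 | (2R,3R,5Z,8R)-8-{[(tert-butyldiphenylsilyl)oxy]methyl}-2-ethyl-3-[(triethylsilyl)oxy]-3,4,7,8-tetrahydro-2H-oxocine | CC(C)(C)[Si](c1ccccc1)(c1ccccc1)OC[C@H]1C/C=C\C[C@@H](O[Si](CC)(CC)CC)[C@@H](CC)O1 | intermediate
27 | (2R,3R,5Z,8R)-8-{[(tert-butyldiphenylsilyl)oxy]methyl}-2-ethyl-3,4,7,8-tetrahydro-2H-oxocin-3-ol | CC(C)(C)[Si](c1ccccc1)(c1ccccc1)OC[C@H]1C/C=C\C[C@@H](O)[C@@H](CC)O1 | intermediate
28 | tert-butyl{[(2R,4Z,7S,8R)-7-bromo-8-ethyl-3,6,7,8-tetrahydro-2H-oxocin-2-yl]methoxy}diphenylsilane | CC(C)(C)[Si](c1ccccc1)(c1ccccc1)OC[C@H]1C/C=C\C[C@H](Br)[C@@H](CC)O1 | intermediate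
29 | [(2R,4Z,7S,8R)-7-bromo-8-ethyl-3,6,7,8-tetrahydro-2H-oxocin-2-yl]methanol | OC[C@H]1C/C=C\C[C@H](Br)[C@@H](CC)O1 | intermediate
30 | (2R,4Z,7S,8R)-7-bromo-8-ethyl-3,6,7,8-tetrahydro-2H-oxocine-2-carbaldehyde | O=C[C@H]1C/C=C\C[C@H](Br)[C@@H](CC)O1 | intermediate
31 | 1-(tert-butyldimethylsilyloxy)-1-methoxyethene | C=C(OC)O[Si](C)(C)C(C)(C)C | starting material
32 | methyl (3R)-3-[(2R,4Z,7S,8R)-7-bromo-8-ethyl-3,6,7,8-tetrahydro-2H-oxocin-2-yl]-3-hydroxypropanoate | COC(=O)C[C@@H](O)[C@H]1C/C=C\C[C@H](Br)[C@@H](CC)O1 | intermediate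
33 | methyl (3R)-3-[(2R,4Z,7S,8R)-7-bromo-8-ethyl-3,6,7,8-tetrahydro-2H-oxocin-2-yl]-3-[(triethylsilyl)oxy]propanoate | COC(=O)C[C@@H](O[Si](CC)(CC)CC)[C@H]1C/C=C\C[C@H](Br)[C@@H](CC)O1 | intermediate
34 | (3R)-3-[(2R,4Z,7S,8R)-7-bromo-8-ethyl-3,6,7,8-tetrahydro-2H-oxocin-2-yl]-3-[(triethylsilyl)oxy]propanal | O=CC[C@@H](O[Si](CC)(CC)CC)[C@H]1C/C=C\C[C@H](Br)[C@@H](CC)O1 | intermediate
35 | 3-bromo-1-(trimethylsilyl)prop-1-yne | C[Si](C)(C)C#CCBr | starting material
36 | triethyl phosphite | CCOP(OCC)OCC | starting material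
37 | diethyl [3-(trimethylsilyl)prop-2-yn-1-yl]phosphonate | CCOP(=O)(CC#C[Si](C)(C)C)OCC | intermediate
38 | lithiated phosphonate (α-lithio derivative of 37) | [Li+].CCOP(=O)([CH-]C#C[Si](C)(C)C)OCC | intermediate
39 | (3E,6R)-6-[(2R,4Z,7S,8R)-7-bromo-8-ethyl-3,6,7,8-tetrahydro-2H-oxocin-2-yl]-6-[(triethylsilyl)oxy]-1-(trimethylsilyl)hex-3-en-1-yne | C[Si](C)(C)C#C/C=C/C[C@@H](O[Si](CC)(CC)CC)[C@H]1C/C=C\C[C@H](Br)[C@@H](CC)O1 | intermediate
40 | (1R,3E)-1-[(2R,4Z,7S,8R)-7-bromo-8-ethyl-3,6,7,8-tetrahydro-2H-oxocin-2-yl]hex-3-en-5-yn-1-ol | C#C/C=C/C[C@@H](O)[C@H]1C/C=C\C[C@H](Br)[C@@H](CC)O1 | intermediate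
41 | (1R,3E)-1-[(2R,4Z,7S,8R)-7-bromo-8-ethyl-3,6,7,8-tetrahydro-2H-oxocin-2-yl]hex-3-en-5-yn-1-yl acetate | C#C/C=C/C[C@@H](OC(C)=O)[C@H]1C/C=C\C[C@H](Br)[C@@H](CC)O1 | target

**Step count and risk**

Total step count: 28. Longest linear sequence: 26 (steps 1–5, 7–24 and 26–28, from dimethyl (R)-malate). Steps 6 and 25 are one-step reagent branches.

Steps most likely to fail:

Step 10. The facial selectivity of the enolate oxidation may be poor or reversed, delivering oxygen trans to the C7 substituent; every later centre (C13 by the tethered hydrosilation, C12 by inversion) depends on this one. Fallback, setting out from lactone 15: the same oxidation would then give the epimeric (3S,5Z,8R)-hydroxy lactone F2. This is inverted at C12 under Mitsunobu conditions (ClCH2CO2H, PPh3, DIAD, toluene, 0 °C → rt) to the (3R)-chloroacetate F3. The chloroacetyl group is then removed with thiourea and NaHCO3 in EtOH at 50 °C, neutral conditions that do not open the eight-membered lactone, and the route is rejoined at 17.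

Step 19. Displacement at the hindered C12 carbinol next to the ring oxygen may be overtaken by E2 elimination towards the allylic C11 hydrogens, or by participation of the ring oxygen leading to retention or ring contraction. Fallback, setting out from alcohol 27: sulfonylation with ClCH2SO2Cl and 2,6-lutidine in CH2Cl2 at 0 °C gives the chloromethanesulfonate F4, a small and very reactive leaving group. Displacement with LiBr in THF/DMF at 40 °C then proceeds by clean SN2 inversion without a phosphonium intermediate, and the route is rejoined at bromide 28.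

Step 9. The selenoxide elimination towards the acetal carbon needs high temperature, and the ketene acetal may be lost before it rearranges, by re-addition of benzeneselenenic acid or by hydrolysis to a hydroxy acetate. The cis-dioxane must also leave its diequatorial chair to reach the reactive geometry. Fallback, setting out from diol 7: 1,1'-carbonyldiimidazole in CH2Cl2 converts the diol into the cyclic carbonate F1. Methylenation of the carbonate carbonyl with Cp2TiMe2 in toluene at 110 °C then generates the same ketene acetal 14 in a selenium-free, aprotic medium, where it rearranges in the same flask, and the route is rejoined at lactone 15.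

Further compounds
F1 | step 9 | (4S,6R)-4-ethenyl-6-{[(tert-butyldiphenylsilyl)oxy]methyl}-1,3-dioxan-2-one | O=C1O[C@H](C=C)C[C@H](CO[Si](c2ccccc2)(c2ccccc2)C(C)(C)C)O1
F2 | step 10 | (3S,5Z,8R)-8-{[(tert-butyldiphenylsilyl)oxy]methyl}-3-hydroxy-3,4,7,8-tetrahydro-2H-oxocin-2-one | CC(C)(C)[Si](c1ccccc1)(c1ccccc1)OC[C@H]1C/C=C\C[C@H](O)C(=O)O1
F3 | step 10 | (3R,5Z,8R)-8-{[(tert-butyldiphenylsilyl)oxy]methyl}-2-oxo-3,4,7,8-tetrahydro-2H-oxocin-3-yl chloroacetate | CC(C)(C)[Si](c1ccccc1)(c1ccccc1)OC[C@H]1C/C=C\C[C@@H](OC(=O)CCl)C(=O)O1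
F4 | step 19 | (2R,3R,5Z,8R)-8-{[(tert-butyldiphenylsilyl)oxy]methyl}-2-ethyl-3,4,7,8-tetrahydro-2H-oxocin-3-yl chloromethanesulfonate | CC(C)(C)[Si](c1ccccc1)(c1ccccc1)OC[C@H]1C/C=C\C[C@@H](OS(=O)(=O)CCl)[C@@H](CC)O1
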